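**Retrosynthetic overview**

1. The target is a trans-(2S,3R)-2-aryl-2,3-dihydrobenzofuran. Late disconnections are two aryl silyl ethers, the cinnamyl ester (Mitsunobu) and the C5 hydroxypropenyl chain (Stille coupling on a C5 bromide).
2. Key disconnection: the O1–C2 bond. The dihydrofuran ring is the only ring built; ring A, the syringyl ring and both benzoate rings are bought arenes. It is closed from acyclic triol 15 and orthoester 18: a temporary 1,3-dioxane ring forms first in the same flask and is traded for the dihydrofuran ring while its aroyl carbon remains as the ester on the C3 CH2O arm.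
3. Enabling feature: C2 is benzylic to the 4-oxy-3,5-dimethoxyphenyl ring, whose para oxygen makes it a latent quinone methide carbon. O1 is a phenolic oxygen of ring A ortho to C3a. The oxygen of the C3 hydroxymethyl arm lies 1,3 to the C2 oxygen, so one orthoester carbon can bridge both.
4. Triol 15 comes from an Evans syn aldol of arylacetyl imide 9 with silylated syringaldehyde 11, then LiBH4. Imide 9 comes from 4-bromo-2-methoxyphenol by O-allylation, Claisen rearrangement and oxidative cleavage. C3 is set in the aldol and C2 in the key step.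

Key step: step 10

Remark: dihydrobenzofuran numbering (O1, C2, C3, C3a to C7a; ring A is the benzo ring) is used for late compounds; closure at C2 is assumed to run through ionisation of the benzylic C–O bond, so the carbinol configuration of 15 is not transferred and C3 alone dictates C2.

**Route**

Step 1
Reactants: 1 4-bromo-2-methoxyphenol
Product: 2 1-(allyloxy)-4-bromo-2-methoxybenzene
Conditions: allyl bromide, K2CO3, acetone, reflux
Reagents that add atoms: allyl bromide, C=CCBr
Why: Williamson O-alkylation of the phenoxide (SN2 on the allyl halide); no stereocentre is involved.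

Step 2
Reactants: 2 1-(allyloxy)-4-bromo-2-methoxybenzene
Product: 3 2-allyl-4-bromo-6-methoxyphenol
Conditions: N,N-diethylaniline, 190 °C
Reagents that add atoms: none
Why: Aromatic Claisen rearrangement ([3,3] shift, then tautomerisation) should deliver the allyl group to the only free ortho carbon, since the other ortho position carries OMe and the para position Br.

Step 3
Reactants: 3 2-allyl-4-bromo-6-methoxyphenol
Product: 4 2-allyl-4-bromo-6-methoxyphenyl pivalate
Conditions: t-BuCOCl, Et3N, DMAP (cat.), CH2Cl2, 0 °C → rt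
Reagents that add atoms: pivaloyl chloride, CC(C)(C)C(Cl)=O
Why: DMAP-catalysed O-acylation masks the phenol as a hindered aryl ester that should survive ozonolysis, chlorite oxidation and boron enolisation and is cleaved by hydride in step 8.

Step 4
Reactants: 4 2-allyl-4-bromo-6-methoxyphenyl pivalate
Product: 6 2-[5-bromo-3-methoxy-2-(pivaloyloxy)phenyl]acetic acid, via arylacetaldehyde 5 (not isolated)
Conditions: O3, CH2Cl2, −78 °C, then PPh3; crude aldehyde with NaClO2, NaH2PO4, 2-methylbut-2-ene, t-BuOH/H2O, 0 °C → rt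
Reagents that add atoms: ozone, [O-][O+]=O; sodium chlorite, [Na+].[O-]Cl=O
Why: Ozonolysis of the terminal alkene (the acylated, brominated arene is much less reactive) followed by Pinnick oxidation of the crude aldehyde should give the arylacetic acid.

Step 5
Reactants: 6 2-[5-bromo-3-methoxy-2-(pivaloyloxy)phenyl]acetic acid; 7 (S)-4-benzyloxazolidin-2-one
Product: 9 2-{2-[(S)-4-benzyl-2-oxooxazolidin-3-yl]-2-oxoethyl}-4-bromo-6-methoxyphenyl pivalate, via mixed pivalic anhydride 8 (not isolated)
Conditions: t-BuCOCl, Et3N, THF, −20 °C; then 7, LiCl, −20 °C → rt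
Reagents that add atoms: none
Why: N-acylation of the oxazolidinone through the mixed anhydride under LiCl/Et3N activation avoids a strong base that would attack the aryl pivalate.

Step 6
Reactants: 10 4-hydroxy-3,5-dimethoxybenzaldehyde (syringaldehyde)
Product: 11 4-(tert-butyldimethylsilyloxy)-3,5-dimethoxybenzaldehyde
Conditions: TBSCl, imidazole, DMF, rt
Reagents that add atoms: tert-butyldimethylsilyl chloride, CC(C)(C)[Si](C)(C)Cl
Why: Imidazole-promoted O-silylation removes the acidic phenol before the boron aldol and gives a silyl ether that fluoride cleaves at the end.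

Step 7
Reactants: 9 2-{2-[(S)-4-benzyl-2-oxooxazolidin-3-yl]-2-oxoethyl}-4-bromo-6-methoxyphenyl pivalate; 11 4-(tert-butyldimethylsilyloxy)-3,5-dimethoxybenzaldehyde
Product: 14 (S)-4-benzyl-3-[(2S,3S)-2-(5-bromo-3-methoxy-2-pivaloyloxyphenyl)-3-(4-tert-butyldimethylsilyloxy-3,5-dimethoxyphenyl)-3-hydroxypropanoyl]oxazolidin-2-one, via boron enolate 12 (not isolated), via boron aldolate 13 (not isolated)
Conditions: Bu2BOTf, i-Pr2NEt, CH2Cl2, 0 °C; 11, −78 → 0 °C; then pH 7 phosphate buffer, MeOH, 30% H2O2, 0 °C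
Reagents that add atoms: none
Why: Evans syn aldol: the Z-dibutylboron enolate reacts through a Zimmerman–Traxler chair with the oxazolidinone carbonyl turned away from boron, so the aldehyde adds to the enolate face opposite the benzyl group and sets the α-carbon (S here, the future C3 of the target) and the carbinol carbon (S).

Step 8
Reactants: 14 (S)-4-benzyl-3-[(2S,3S)-2-(5-bromo-3-methoxy-2-pivaloyloxyphenyl)-3-(4-tert-butyldimethylsilyloxy-3,5-dimethoxyphenyl)-3-hydroxypropanoyl]oxazolidin-2-one
Product: 15 (1S,2R)-2-(5-bromo-2-hydroxy-3-methoxyphenyl)-1-[4-(tert-butyldimethylsilyloxy)-3,5-dimethoxyphenyl]propane-1,3-diol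
Conditions: LiBH4, THF/MeOH, 0 °C → rt; aq. NH4Cl
Reagents that add atoms: none
Why: LiBH4 reduces the exocyclic imide carbonyl to the primary alcohol (reductive removal of the auxiliary) and cleaves the aryl pivalate in the same operation, while the hindered aryl silyl ether and both stereocentres should remain untouched.

Step 9
Reactants: 16 (4-bromophenoxy)(tert-butyl)dimethylsilane
Product: 18 tert-butyldimethyl[4-(trimethoxymethyl)phenoxy]silane, via aryl Grignard reagent 17 (not isolated)
Conditions: Mg, THF, reflux; then C(OMe)4, toluene, 80 °C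
Reagents that add atoms: tetramethyl orthocarbonate, COC(OC)(OC)OC
Why: Magnesium insertion gives the aryl Grignard reagent, which displaces one methoxide from the orthocarbonate (Tschitschibabin-type orthoester synthesis); the aryl silyl ether is inert to both events.

Step 10
Reactants: 15 (1S,2R)-2-(5-bromo-2-hydroxy-3-methoxyphenyl)-1-[4-(tert-butyldimethylsilyloxy)-3,5-dimethoxyphenyl]propane-1,3-diol; 18 tert-butyldimethyl[4-(trimethoxymethyl)phenoxy]silane
Product: 22 [(2S,3R)-5-bromo-2-[4-(tert-butyldimethylsilyloxy)-3,5-dimethoxyphenyl]-7-methoxy-2,3-dihydrobenzofuran-3-yl]methyl 4-(tert-butyldimethylsilyloxy)benzoate, via cyclic orthoester 19 (not isolated), via dioxanylium ion 20 (not isolated), via benzylic cation 21 (not isolated)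
Conditions: 18, PPTS (cat.), 4 Å molecular sieves, CH2Cl2, rt; evaporate; BF3·OEt2 (20 mol%), CH2Cl2, −40 → 0 °C; aq. NaHCO3
Reagents that add atoms: none
Why: Proposed new method: PPTS-catalysed exchange ties the two diol oxygens of 15 into the six-membered 2-aryl-2-methoxy-1,3-dioxane 19 (mixed orthoesters that also engage the phenol drain to the same ion), and BF3·OEt2 removes methoxide to give the 2-aryl-1,3-dioxan-2-ylium ion 20, whose C–O bond at the benzylic carbon heterolyses to the para-siloxybenzyl (quinone-methide-like) cation 21 and thereby leaves the aroyl group on the primary oxygen as the finished ester. The phenolic O1 of ring A then closes the dihydrofuran ring by 5-exo attack on this carbon (5-exo-trig on cation 21, 5-exo-tet should the displacement be concerted), which forms the O1–C2 bond. The closest known reaction type is the one-pot orthoester/BF3 cyclisation of 1,2,n-triols to acyloxy tetrahydrofurans through acyloxonium ions (and the orthoester route from diols to halohydrin esters); not yet shown are a six-membered dioxanylium ion, a phenol as the internal nucleophile and opening at an ionisable benzylic carbon. C2 is controlled by the C3 centre made in the aldol: closure on the planar cation places the C2 aryl group trans to the C3 acyloxymethyl arm to avoid eclipsing in the five-membered transition state, and because the product ether can re-ionise under BF3 any cis isomer formed by direct inversion should drain into the more stable trans (2S,3R) isomer. The step needs opening of 20 at the benzylic C–O bond and not at the primary CH2–O bond, secured by the cation-stabilising 4-siloxy-3,5-dimethoxyphenyl ring, and O-closure in preference to loss of the doubly benzylic C3 proton, secured by the five-membered geometry and the low temperature.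

Step 11
Reactants: 23 prop-2-yn-1-ol
Product: 24 (E)-3-(tributylstannyl)prop-2-en-1-ol
Conditions: Bu3SnH, AIBN (cat.), neat, 80 °C
Reagents that add atoms: tributyltin hydride, CCCC[SnH](CCCC)CCCC
Why: Radical hydrostannation of the terminal alkyne under equilibrating conditions should give mainly the E β-stannyl allylic alcohol, separable from its isomers.

Step 12
Reactants: 22 [(2S,3R)-5-bromo-2-[4-(tert-butyldimethylsilyloxy)-3,5-dimethoxyphenyl]-7-methoxy-2,3-dihydrobenzofuran-3-yl]methyl 4-(tert-butyldimethylsilyloxy)benzoate; 24 (E)-3-(tributylstannyl)prop-2-en-1-ol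
Product: 25 [(2S,3R)-2-[4-(tert-butyldimethylsilyloxy)-3,5-dimethoxyphenyl]-5-[(E)-3-hydroxyprop-1-en-1-yl]-7-methoxy-2,3-dihydrobenzofuran-3-yl]methyl 4-(tert-butyldimethylsilyloxy)benzoate
Conditions: Pd(PPh3)4 (5 mol%), toluene, 100 °C
Reagents that add atoms: none
Why: Stille coupling (oxidative addition of the aryl bromide to zerovalent palladium, transmetallation with retention of alkene geometry, reductive elimination) installs the E-hydroxypropenyl chain without base, so the ester, the silyl ethers and C2/C3 should be untouched.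

Step 13
Reactants: 25 [(2S,3R)-2-[4-(tert-butyldimethylsilyloxy)-3,5-dimethoxyphenyl]-5-[(E)-3-hydroxyprop-1-en-1-yl]-7-methoxy-2,3-dihydrobenzofuran-3-yl]methyl 4-(tert-butyldimethylsilyloxy)benzoate; 26 4-hydroxybenzoic acid
Product: 27 (E)-3-[(2S,3R)-3-{[4-(tert-butyldimethylsilyloxy)benzoyloxy]methyl}-2-[4-(tert-butyldimethylsilyloxy)-3,5-dimethoxyphenyl]-7-methoxy-2,3-dihydrobenzofuran-5-yl]allyl 4-hydroxybenzoate
Conditions: PPh3, DIAD, THF, 0 °C → rt
Reagents that add atoms: none
Why: Mitsunobu esterification: the carboxylic acid, far more acidic than its own phenol, is the pronucleophile and displaces the primary allylic oxyphosphonium at the unhindered terminus, so the E-cinnamyl ester should form without phenol protection.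

Step 14
Reactants: 27 (E)-3-[(2S,3R)-3-{[4-(tert-butyldimethylsilyloxy)benzoyloxy]methyl}-2-[4-(tert-butyldimethylsilyloxy)-3,5-dimethoxyphenyl]-7-methoxy-2,3-dihydrobenzofuran-5-yl]allyl 4-hydroxybenzoate
Product: 28 quiquesetinerviusin B
Conditions: TBAF, AcOH (1:1), THF, 0 °C
Reagents that add atoms: none
Why: Fluoride cleaves both aryl silyl ethers while the acetic acid buffer keeps the liberated phenoxides protonated, so neither benzoate ester nor the para-hydroxybenzylic C2–O1 bond (and hence C2/C3) should be disturbed.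

**Compound list**

1 | 4-bromo-2-methoxyphenol | COc1cc(Br)ccc1O | starting material
2 | 1-(allyloxy)-4-bromo-2-methoxybenzene | COc1cc(Br)ccc1OCC=C | intermediate
3 | 2-allyl-4-bromo-6-methoxyphenol | COc1cc(Br)cc(CC=C)c1O | intermediate
4 | 2-allyl-4-bromo-6-methoxyphenyl pivalate | COc1cc(Br)cc(CC=C)c1OC(=O)C(C)(C)C | intermediate
5 | 4-bromo-2-methoxy-6-(2-oxoethyl)phenyl pivalate | COc1cc(Br)cc(CC=O)c1OC(=O)C(C)(C)C | intermediate (not isolated)
6 | 2-[5-bromo-3-methoxy-2-(pivaloyloxy)phenyl]acetic acid | COc1cc(Br)cc(CC(=O)O)c1OC(=O)C(C)(C)C | intermediate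
7 | (S)-4-benzyloxazolidin-2-one | O=C1N[C@@H](Cc2ccccc2)CO1 | starting material
8 | 2-[5-bromo-3-methoxy-2-(pivaloyloxy)phenyl]acetic pivalic anhydride | COc1cc(Br)cc(CC(=O)OC(=O)C(C)(C)C)c1OC(=O)C(C)(C)C | intermediate (not isolated)
9 | 2-{2-[(S)-4-benzyl-2-oxooxazolidin-3-yl]-2-oxoethyl}-4-bromo-6-methoxyphenyl pivalate | COc1cc(Br)cc(CC(=O)N2C(=O)OC[C@@H]2Cc2ccccc2)c1OC(=O)C(C)(C)C | intermediate
10 | 4-hydroxy-3,5-dimethoxybenzaldehyde (syringaldehyde) | COc1cc(C=O)cc(OC)c1O | starting material
11 | 4-(tert-butyldimethylsilyloxy)-3,5-dimethoxybenzaldehyde | COc1cc(C=O)cc(OC)c1O[Si](C)(C)C(C)(C)C | intermediate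
12 | Z-dibutylboron enolate of 9 | CCCCB(CCCC)O/C(N1C(=O)OC[C@@H]1Cc1ccccc1)=C\c1cc(Br)cc(OC)c1OC(=O)C(C)(C)C | intermediate (not isolated)
13 | O-dibutylboryl aldolate of 14 | COc1cc([C@@H](OB(CCCC)CCCC)[C@@H](C(=O)N2C(=O)OC[C@@H]2Cc2ccccc2)c2cc(Br)cc(OC)c2OC(=O)C(C)(C)C)cc(OC)c1O[Si](C)(C)C(C)(C)C | intermediate (not isolated)
14 | (S)-4-benzyl-3-[(2S,3S)-2-(5-bromo-3-methoxy-2-pivaloyloxyphenyl)-3-(4-tert-butyldimethylsilyloxy-3,5-dimethoxyphenyl)-3-hydroxypropanoyl]oxazolidin-2-one | COc1cc([C@@H](O)[C@@H](C(=O)N2C(=O)OC[C@@H]2Cc2ccccc2)c2cc(Br)cc(OC)c2OC(=O)C(C)(C)C)cc(OC)c1O[Si](C)(C)C(C)(C)C | intermediate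
15 | (1S,2R)-2-(5-bromo-2-hydroxy-3-methoxyphenyl)-1-[4-(tert-butyldimethylsilyloxy)-3,5-dimethoxyphenyl]propane-1,3-diol | COc1cc([C@@H](O)[C@@H](CO)c2cc(Br)cc(OC)c2O)cc(OC)c1O[Si](C)(C)C(C)(C)C | intermediate
16 | (4-bromophenoxy)(tert-butyl)dimethylsilane | CC(C)(C)[Si](C)(C)Oc1ccc(Br)cc1 | starting material
17 | 4-(tert-butyldimethylsilyloxy)phenylmagnesium bromide | CC(C)(C)[Si](C)(C)Oc1ccc([Mg]Br)cc1 | intermediate (not isolated)
18 | tert-butyldimethyl[4-(trimethoxymethyl)phenoxy]silane | COC(OC)(OC)c1ccc(O[Si](C)(C)C(C)(C)C)cc1 | intermediate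
19 | 4-bromo-2-{(4S,5R)-2-[4-(tert-butyldimethylsilyloxy)phenyl]-4-[4-(tert-butyldimethylsilyloxy)-3,5-dimethoxyphenyl]-2-methoxy-1,3-dioxan-5-yl}-6-methoxyphenol (both epimers at the orthoester carbon) | COc1cc([C@H]2OC(OC)(c3ccc(O[Si](C)(C)C(C)(C)C)cc3)OC[C@H]2c2cc(Br)cc(OC)c2O)cc(OC)c1O[Si](C)(C)C(C)(C)C | intermediate (not isolated)
20 | (4S,5R)-5-(5-bromo-2-hydroxy-3-methoxyphenyl)-2-[4-(tert-butyldimethylsilyloxy)phenyl]-4-[4-(tert-butyldimethylsilyloxy)-3,5-dimethoxyphenyl]-1,3-dioxan-2-ylium ion | COc1cc([C@H]2OC(c3ccc(O[Si](C)(C)C(C)(C)C)cc3)=[O+]C[C@H]2c2cc(Br)cc(OC)c2O)cc(OC)c1O[Si](C)(C)C(C)(C)C | intermediate (not isolated)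
21 | ring-opened para-siloxybenzyl cation (O-silylated quinone methide form) carrying the (R)-2-(5-bromo-2-hydroxy-3-methoxyphenyl)-3-[4-(tert-butyldimethylsilyloxy)benzoyloxy]propylidene chain | COC1=CC(=C[C@@H](COC(=O)c2ccc(O[Si](C)(C)C(C)(C)C)cc2)c2cc(Br)cc(OC)c2O)C=C(OC)C1=[O+][Si](C)(C)C(C)(C)C | intermediate (not isolated)
22 | [(2S,3R)-5-bromo-2-[4-(tert-butyldimethylsilyloxy)-3,5-dimethoxyphenyl]-7-methoxy-2,3-dihydrobenzofuran-3-yl]methyl 4-(tert-butyldimethylsilyloxy)benzoate | COc1cc([C@H]2Oc3c(OC)cc(Br)cc3[C@@H]2COC(=O)c2ccc(O[Si](C)(C)C(C)(C)C)cc2)cc(OC)c1O[Si](C)(C)C(C)(C)C | intermediate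
23 | prop-2-yn-1-ol | C#CCO | starting material
24 | (E)-3-(tributylstannyl)prop-2-en-1-ol | CCCC[Sn](CCCC)(CCCC)/C=C/CO | intermediate
25 | [(2S,3R)-2-[4-(tert-butyldimethylsilyloxy)-3,5-dimethoxyphenyl]-5-[(E)-3-hydroxyprop-1-en-1-yl]-7-methoxy-2,3-dihydrobenzofuran-3-yl]methyl 4-(tert-butyldimethylsilyloxy)benzoate | COc1cc([C@H]2Oc3c(OC)cc(/C=C/CO)cc3[C@@H]2COC(=O)c2ccc(O[Si](C)(C)C(C)(C)C)cc2)cc(OC)c1O[Si](C)(C)C(C)(C)C | intermediate
26 | 4-hydroxybenzoic acid | O=C(O)c1ccc(O)cc1 | starting material
27 | (E)-3-[(2S,3R)-3-{[4-(tert-butyldimethylsilyloxy)benzoyloxy]methyl}-2-[4-(tert-butyldimethylsilyloxy)-3,5-dimethoxyphenyl]-7-methoxy-2,3-dihydrobenzofuran-5-yl]allyl 4-hydroxybenzoate | COc1cc([C@H]2Oc3c(OC)cc(/C=C/COC(=O)c4ccc(O)cc4)cc3[C@@H]2COC(=O)c2ccc(O[Si](C)(C)C(C)(C)C)cc2)cc(OC)c1O[Si](C)(C)C(C)(C)C | intermediate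
28 | quiquesetinerviusin B, (E)-3-[(2S,3R)-2-(4-hydroxy-3,5-dimethoxyphenyl)-3-[(4-hydroxybenzoyloxy)methyl]-7-methoxy-2,3-dihydrobenzofuran-5-yl]allyl 4-hydroxybenzoate | COc1cc([C@H]2Oc3c(OC)cc(/C=C/COC(=O)c4ccc(O)cc4)cc3[C@@H]2COC(=O)c2ccc(O)cc2)cc(OC)c1O | target

**Step count and risks**

Total steps: 14. Longest linear sequence: 11 steps (1, 2, 3, 4, 5, 7, 8, 10, 12, 13, 14).

Steps most likely to fail:

1. Step 10. The benzylic C–O bond may ionise before the orthoester has formed, which closes the ring without acyl transfer. The cation may also be captured by methanol or lose the C3 proton, or closure with inversion may give the cis ring isomer faster than it equilibrates. The fallback uses known chemistry and sets out from triol 15 and aryl bromide 16. Triol 15 is cyclised by the established acid-promoted dehydrative closure of such diols (BF3·OEt2, CH2Cl2, −20 °C) to the trans carbinol [(2S,3R)-5-bromo-2-[4-(tert-butyldimethylsilyloxy)-3,5-dimethoxyphenyl]-7-methoxy-2,3-dihydrobenzofuran-3-yl]methanol F1. Grignard reagent 17, made from 16 as in step 9, is quenched with CO2 and acidified to give 4-(tert-butyldimethylsilyloxy)benzoic acid F2. Steglich esterification of F1 with F2 (EDC, DMAP, CH2Cl2) comes back to the route at compound 22.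

2. Step 12. Oxidative addition into the electron-rich aryl bromide may be slow, so that protodestannylation of the hydroxyallyl stannane and thermal loss of aryl silyl groups outrun the coupling. The fallback sets out from 22 and replaces the Stille coupling by a Suzuki–Miyaura coupling with commercial (E)-tert-butyldimethyl{[3-(4,4,5,5-tetramethyl-1,3,2-dioxaborolan-2-yl)allyl]oxy}silane (Pd(OAc)2, SPhos, K3PO4, toluene/H2O, 60 °C). This gives the allylic silyl ether [(2S,3R)-5-[(E)-3-(tert-butyldimethylsilyloxy)prop-1-en-1-yl]-2-[4-(tert-butyldimethylsilyloxy)-3,5-dimethoxyphenyl]-7-methoxy-2,3-dihydrobenzofuran-3-yl]methyl 4-(tert-butyldimethylsilyloxy)benzoate F3. Its primary alkyl silyl ether is then cleaved selectively with PPTS in MeOH/CH2Cl2 (aryl silyl ethers are stable to mild acid), which comes back to the route at compound 25.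

3. Step 13. The activated electron-rich cinnamyl alcohol may alkylate the phenolic oxygen of the acid or of the product, or ionise and give branched and ether by-products. The fallback sets out from 25 and uses carbodiimide esterification (EDC, DMAP, CH2Cl2) with the silyl-protected acid 4-(tert-butyldimethylsilyloxy)benzoic acid F2, prepared as in the first fallback. This gives the tris(silyl ether) (E)-3-[(2S,3R)-3-{[4-(tert-butyldimethylsilyloxy)benzoyloxy]methyl}-2-[4-(tert-butyldimethylsilyloxy)-3,5-dimethoxyphenyl]-7-methoxy-2,3-dihydrobenzofuran-5-yl]allyl 4-(tert-butyldimethylsilyloxy)benzoate F4. Treatment with TBAF/AcOH as in step 14 removes all three silyl groups and comes back to the route at compound 28.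

Further compounds
F1 | step 10 | [(2S,3R)-5-bromo-2-[4-(tert-butyldimethylsilyloxy)-3,5-dimethoxyphenyl]-7-methoxy-2,3-dihydrobenzofuran-3-yl]methanol | COc1cc([C@H]2Oc3c(OC)cc(Br)cc3[C@@H]2CO)cc(OC)c1O[Si](C)(C)C(C)(C)C
F2 | step 10 | 4-(tert-butyldimethylsilyloxy)benzoic acid | CC(C)(C)[Si](C)(C)Oc1ccc(cc1)C(O)=O
F3 | step 12 | [(2S,3R)-5-[(E)-3-(tert-butyldimethylsilyloxy)prop-1-en-1-yl]-2-[4-(tert-butyldimethylsilyloxy)-3,5-dimethoxyphenyl]-7-methoxy-2,3-dihydrobenzofuran-3-yl]methyl 4-(tert-butyldimethylsilyloxy)benzoate | COc1cc([C@H]2Oc3c(OC)cc(/C=C/CO[Si](C)(C)C(C)(C)C)cc3[C@@H]2COC(=O)c2ccc(O[Si](C)(C)C(C)(C)C)cc2)cc(OC)c1O[Si](C)(C)C(C)(C)C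
F4 | step 13 | (E)-3-[(2S,3R)-3-{[4-(tert-butyldimethylsilyloxy)benzoyloxy]methyl}-2-[4-(tert-butyldimethylsilyloxy)-3,5-dimethoxyphenyl]-7-methoxy-2,3-dihydrobenzofuran-5-yl]allyl 4-(tert-butyldimethylsilyloxy)benzoate | COc1cc([C@H]2Oc3c(OC)cc(/C=C/COC(=O)c4ccc(O[Si](C)(C)C(C)(C)C)cc4)cc3[C@@H]2COC(=O)c2ccc(O[Si](C)(C)C(C)(C)C)cc2)cc(OC)c1O[Si](C)(C)C(C)(C)C
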